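Its constants were drawn at random within sensible limits; the run is a simulation.

In a one-step world each D starts one chain, so a charge of 250 µM of D gives as many chains, but D has other partners here.

    J + D → Z + L (k1 = 32.3 M⁻¹ s⁻¹)
    J + Z → L + Z, rate k2*[Z]*[J] (k2 = 1040 M⁻¹ s⁻¹)
    D + E → D.E (k3 = 70700 M⁻¹ s⁻¹)
    2 D → D2 (k4 = 560 M⁻¹ s⁻¹)

J 5.0 mM; D 5 mol%; E 89 µM; time 15 s

1. average number of monomer units in a chain (chains begun, living or dead) at 15 s
2. part of the J that has reacted at 15 s

- a step written with two of one species runs at k times the square of its concentration and takes two of it each time
- the average divides the monomer in chains by the number of chains begun, living and dead together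
- run time (flask): 15 s

Who takes D first? At their charges E takes it at 6.29 s⁻¹ per D and J at 0.161 s⁻¹ per D, so E is served first, and I reckon F = 161 µM of free D after E.

How does F divide? With J frozen at its charge, initiation is pseudo-first-order. Coupling at first removes D at 0.180 s⁻¹ per D, close to initiation, and it fades as D falls. Integrating this race gives the chain count N = w ln(one + F/w), the Z reached as D tends to zero with J frozen, where w, the level of D at which coupling matches initiation, is 144 µM. My reckoning gives N = 108 µM.

What does N do to J? Held at N for the whole run, Z gives c = 81.5% and dp = 37.7. Z starts from nothing, and the time of initiation per D, 6.19 s, is 41.3% of the run, so my c stands high.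

The forecast gives c = 66% and dp = 37, on “about 90 µM of chains that never die”. On the chain count and on c it differs from my reckoning.

The simulation of the flask gives c = 66.2% and dp = 36.9, with Z at 89.8 µM at 15.0 s, below N.

For the neighbour flask charged with 2 mol% of D, I reckon F = 11.0 µM after E. The same reckoning gives N = 10.6 µM, c = 15.2% and dp = 71.9. That neighbour flask reads Z = 10.1 µM, c = 12.8% and dp = 63.5.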